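## The problem

Compound 15 is a depside. Ring A is a 2-hydroxy-4-methoxy-6-(2-oxopentyl)benzoyl unit, and its C1 carboxyl carbon is esterified to the C1 oxygen of ring B, a 3-hydroxy-5-propylphenyl unit with a free carboxylic acid at C4. There is no stereocentre, so the task is one of connectivity, order of events and functional-group tolerance, not of stereocontrol. The linking ester is an aryl ester of a doubly ortho-substituted benzoic acid. It is hard to form by acyl substitution, and once formed it is an activated ester whose aryloxy group leaves readily under basic or nucleophilic conditions. The side-chain ketone at C6 of ring A is placed so that its enol oxygen can add to the ester carbonyl through a six-membered ring and expel ring B. Any step that holds ketone and aryl ester together under acid or base invites this enol-lactonisation. Ring B is a salicylic acid that can decarboxylate on heating, and each ring has a chelated phenol that must be told apart from its neighbours (the C4 methoxy of ring A, the ester-bearing C1 oxygen of ring B). A late construction of the side chain is possible because C6 of ring A is ortho to the electron-withdrawing ester and the chain is attached through a methylene alpha to a ketone. A C6–Br bond is therefore activated for oxidative addition to zerovalent palladium, and the ring–CH2 bond is exactly the bond that arylation of the terminal enolate of pentan-2-one forms.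

## Retrosynthesis

**15 from 14.** The three O–benzyl bonds (the phenolic ethers at C2 of ring A and C3 of ring B, and the ester at C4 of ring B) are cut last. Benzyl is chosen because hydrogenolysis is neutral. Methyl, acetal or silyl protection would need acid, base or fluoride in the presence of the free ketone and the activated aryl ester. The forward step must remove three benzyl groups from 14 without reducing the ketone and without giving the keto ester time or catalysis to lactonise.

**14 from 11 and 13.** The bond between C6 of ring A and the side-chain methylene is cut. The neighbouring cut, CH2–C(=O), would need a benzylic anion (lateral metalation) that the aryl ester cannot survive. That would force the side chain in before the esterification and carry a lactonisation-prone keto acid, or a ketal and its acidic removal, through the route. Cutting the depside ester last is worse still, because an activated 2-(2-oxopentyl)benzoic acid closes to the isocoumarin instead of acylating a phenol. The aryl–CH2 cut leaves the complete depside 11, with bromine as an inert placeholder at C6, and the five-carbon enol silane 13. The forward reaction must couple at the terminal enolate carbon only, once only, under conditions free of alkoxide or amide base.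

**13 from 12.** The O–Si bond is cut. Kinetic deprotonation of pentan-2-one (12) at the methyl group and silylation fix the enolate position before the coupling, which a free ketone under basic arylation conditions could not guarantee.

**11 from 10 and 10 from 9.** Two O–benzyl bonds on ring B (carboxylic ester and phenolic ether) are cut in one operation to the hydroxy acid 10. The carboxyl of 10 is then traced to the formyl group of 9. The aldehyde level is preferred for ring B because formylation places the carbon para to a hydroxyl with reliable regiochemistry, whereas direct carboxylation of a 5-alkylresorcinol tends to go between the two hydroxyls. The formyl group also hydrogen-bonds its ortho hydroxyl and so differentiates the two phenols.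

**9 from 5 and 7, through 8.** The acyl C–O bond of the depside is cut to the ring A acid 5, activated as its chloride 8, and the dihydroxy aldehyde 7. This is preferred over an O–aryl cut because 7 already holds the oxygen at the right carbon. The forward step must acylate only the unchelated hydroxyl para to the formyl group, with a hindered aroyl chloride.

**5 from 1 through 4, 3 and 2.** The carboxyl carbon of ring A is traced through the aldehyde 4 to a formylation of 1-bromo-3,5-dimethoxybenzene (1). Formylation para to one methoxy and ortho to the other gives 2. Chelation-controlled cleavage of the methoxy ortho to the formyl group gives 3 and so separates the future C2 hydroxyl from the C4 methoxy. Benzylation and oxidation give 4 and then 5. The bromine of 1 ends up at C6 with no separate halogenation step.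

**7 from 6.** The ring–CHO bond is cut. Formylation of 5-propylbenzene-1,3-diol (6) at the position para to one hydroxyl and ortho to the other gives the ring B substitution pattern in one step.

## Roads not taken

**Alternative 1: ring A built by cycloaddition on an ynoate.** The cut is through C1–C2 and C5–C6 of ring A. The protected ring B phenol would be esterified with a ketal-bearing alkynoic acid to give ynoate A2. A2 would then react with the electron-rich diene A3 in a [4+2] cycloaddition, and loss of the methoxy and silyl groups would aromatise the adduct to A1.
- Merits: the depside ester is made from an unhindered alkynoic acid, so the hindered benzoate acylation is avoided. The oxygen pattern of ring A appears directly with C2–OH free and C4–OMe in place. In these two respects this road is better than the chosen plan, which spends four steps on functional-group work on ring A.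
- Weak points: A2 is a beta-substituted ynoate and a sluggish dienophile, and it is also an acylating agent and Michael acceptor. A3 is moisture-sensitive and can add in an open-chain Michael fashion. The acid component of A2 needs several steps of its own.
- Decisive drawback: A1 carries the ketone as a dioxolane. The endgame must therefore hydrolyse a ketal with acid while the aryl ester is present, which are the conditions under which the freed ketone lactonises with loss of ring B.
- Comparison: the chosen plan offers standard aromatic chemistry and a ketone that arrives free under near-neutral conditions one step before 15.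

**Alternative 2: ring B built by cycloaddition around an enol ester.** The cut is through C3–C4 and C5–C6 of ring B. The ring A acid, already carrying the ketal side chain, would be attached as an enol ester to a 1-benzyloxy-1-silyloxy diene, giving A5. Cycloaddition of A5 with benzyl hex-2-ynoate A6 and loss of the benzyloxy and silyl groups would give A4.
- Merits: the ester linkage is formed on an enolate oxygen and not on a phenol. The C3 hydroxyl of ring B emerges free and the carboxyl emerges as its benzyl ester, so the ring B oxygens need no differentiation. That is a real advantage over the selective acylation in step 6.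
- Weak points: the ketene acetal of A5 must be generated with strong base next to an enol ester that is itself an acyl donor, so O-to-C acyl migration threatens. The acyloxy group makes the diene less electron-rich than an alkoxy analogue. A6 has a beta-propyl group and is a poor dienophile.
- Further drawbacks: the ring A acid must receive its side chain before the key step, so the problem the chosen plan solves last is moved earlier and is not removed. A4 again needs acidic ketal cleavage next to the aryl ester.
- Comparison: the chosen plan differentiates the ring B hydroxyls at no cost through the hydrogen bond in 7 and needs no ketal.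

**Alternative 3: O-arylation of the ring A carboxylate.** The cut is between the carboxylate oxygen of ring A and C1 of ring B. Acid A8 and arylboronic acid A9 would be coupled oxidatively with Cu(OTf)2 and base under air to give A7.
- Merits: the new bond is formed at oxygen, so the steric shielding of the carboxyl carbon by two ortho substituents matters little. For the ester-forming step alone this is the better solution, since step 6 of the chosen plan must push a 2,6-disubstituted aroyl chloride onto a phenol. Against this stands the fact that such chlorides ionise easily and do acylate phenoxides.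
- Weak points: A9 is an electron-poor boronic acid with a para ester, so transmetalation to divalent copper should be slow and protodeboronation or oxidative hydroxylation competitive. Making A9 means removing the native C1 oxygen of ring B and replacing it with boron, only to bond that carbon to oxygen again. The chosen plan uses phenol 7, one step from 6.
- Further drawbacks: A8 must already hold the side chain as a ketal, so A7 has the same acid-mediated endgame as the other two alternatives.

Key step: step 10

Assumption: compounds 1, 6 and 12 and all reagents in the Conditions lines are taken as commercial, and 13 is used freshly distilled and free of its internal regioisomer.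

## Route

Step 1
Reactants: 1 1-bromo-3,5-dimethoxybenzene
Product: 2 2-bromo-4,6-dimethoxybenzaldehyde
Conditions: POCl3, DMF, 0 °C → 90 °C; then aq. NaOAc
Reagents that add atoms: N,N-dimethylformamide CN(C)C=O (formyl carbon); water O (carbonyl oxygen, on hydrolysis of the iminium salt)
Why: Vilsmeier–Haack formylation; the chloroiminium ion attacks the position para to one methoxy and ortho to the other, next to bromine, which is the most activated site that is not flanked by two methoxy groups.

Step 2
Reactants: 2 2-bromo-4,6-dimethoxybenzaldehyde
Product: 3 2-bromo-6-hydroxy-4-methoxybenzaldehyde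
Conditions: BCl3, CH2Cl2, −78 °C → 0 °C; then H2O
Reagents that add atoms: none
Why: Chelation-controlled ether cleavage; boron binds the aldehyde oxygen and delivers chloride to the methyl of the ortho methoxy through a six-membered chelate, so the para methoxy should stay intact.

Step 3
Reactants: 3 2-bromo-6-hydroxy-4-methoxybenzaldehyde
Product: 4 2-(benzyloxy)-6-bromo-4-methoxybenzaldehyde
Conditions: BnBr, K2CO3, DMF, rt
Reagents that add atoms: benzyl bromide BrCc1ccccc1
Why: Williamson etherification of the only phenol; the benzyl ether survives every later step and is removed by hydrogenolysis at the end.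

Step 4
Reactants: 4 2-(benzyloxy)-6-bromo-4-methoxybenzaldehyde
Product: 5 2-(benzyloxy)-6-bromo-4-methoxybenzoic acid
Conditions: NaClO2, NaH2PO4, 2-methyl-2-butene, t-BuOH/THF/H2O, rt
Reagents that add atoms: sodium chlorite [Na+].[O-]Cl=O
Why: Pinnick oxidation; chlorous acid oxidises hindered, non-enolisable aryl aldehydes cleanly, and the alkene scavenger removes hypochlorous acid before it can chlorinate the electron-rich ring.

Step 5
Reactants: 6 5-propylbenzene-1,3-diol
Product: 7 2,4-dihydroxy-6-propylbenzaldehyde
Conditions: POCl3, DMF, 0 °C → rt; then H2O, 50 °C
Reagents that add atoms: N,N-dimethylformamide CN(C)C=O (formyl carbon); water O (carbonyl oxygen, on hydrolysis of the iminium salt)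
Why: Vilsmeier–Haack formylation of a resorcinol; attack para to one hydroxyl and ortho to the other is favoured over the position between the two hydroxyls, which sets the ring B pattern of 15.

Step 6
Reactants: 5 2-(benzyloxy)-6-bromo-4-methoxybenzoic acid; 7 2,4-dihydroxy-6-propylbenzaldehyde
Product: 9 4-formyl-3-hydroxy-5-propylphenyl 2-(benzyloxy)-6-bromo-4-methoxybenzoate, via 2-(benzyloxy)-6-bromo-4-methoxybenzoyl chloride 8 (not isolated)
Conditions: (COCl)2, DMF (cat.), CH2Cl2, 0 °C → rt; evaporate; then 7, Et3N, CH2Cl2, 0 °C → rt
Reagents that add atoms: oxalyl chloride ClC(=O)C(Cl)=O (supplies the chlorine of 8 only; no atom of it remains in 9)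
Why: Acyl chloride formation followed by O-acylation of a phenol; the hydroxyl para to the formyl group of 7 is the more acidic and unchelated one, while the ortho hydroxyl is held in a hydrogen bond to the aldehyde, so mono-acylation at the future C1 oxygen of ring B is expected. Doubly ortho-substituted, donor-bearing aroyl chlorides ionise readily and acylate phenoxides despite the hindrance.

Step 7
Reactants: 9 4-formyl-3-hydroxy-5-propylphenyl 2-(benzyloxy)-6-bromo-4-methoxybenzoate
Product: 10 4-{[2-(benzyloxy)-6-bromo-4-methoxybenzoyl]oxy}-2-hydroxy-6-propylbenzoic acid
Conditions: NaClO2, NaH2PO4, 2-methyl-2-butene (large excess), t-BuOH/THF/H2O, 0 °C → rt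
Reagents that add atoms: sodium chlorite [Na+].[O-]Cl=O
Why: Pinnick oxidation of a salicylaldehyde; the weakly acidic buffer leaves the aryl ester alone, and the acyloxy group para to the aldehyde lowers the electron density of ring B so that the scavenger can outrun ring chlorination.

Step 8
Reactants: 10 4-{[2-(benzyloxy)-6-bromo-4-methoxybenzoyl]oxy}-2-hydroxy-6-propylbenzoic acid
Product: 11 3-(benzyloxy)-4-(benzyloxycarbonyl)-5-propylphenyl 2-(benzyloxy)-6-bromo-4-methoxybenzoate
Conditions: BnBr (2.5 equiv), K2CO3, DMF, rt → 50 °C
Reagents that add atoms: benzyl bromide BrCc1ccccc1
Why: Double O-alkylation (carboxylate first, then the chelated phenoxide) in one operation; the depside carbonyl is shielded by bromine and benzyloxy in both ortho positions and should resist carbonate and phenoxide under these conditions.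

Step 9
Reactants: 12 pentan-2-one
Product: 13 2-(trimethylsilyloxy)pent-1-ene
Conditions: LiN(i-Pr)2, THF, −78 °C; then Me3SiCl, −78 °C → rt; fractional distillation
Reagents that add atoms: chlorotrimethylsilane C[Si](C)(C)Cl
Why: Kinetic enolisation and O-silylation; the hindered amide base removes a methyl proton faster than a methylene proton at low temperature, and trapping on oxygen fixes the terminal enolate position.

Step 10
Reactants: 11 3-(benzyloxy)-4-(benzyloxycarbonyl)-5-propylphenyl 2-(benzyloxy)-6-bromo-4-methoxybenzoate; 13 2-(trimethylsilyloxy)pent-1-ene
Product: 14 3-(benzyloxy)-4-(benzyloxycarbonyl)-5-propylphenyl 2-(benzyloxy)-4-methoxy-6-(2-oxopentyl)benzoate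
Conditions: 13 (2 equiv), Pd(OAc)2 (5 mol %), P(t-Bu)3 (10 mol %), Bu3SnF (1.5 equiv), toluene, 85 °C
Reagents that add atoms: none
Why: Pd(OAc)2 is reduced in situ to a zerovalent palladium–P(t-Bu)3 complex, which inserts into the C6–Br bond of 11; the ortho ester lowers the electron density at C6 and assists this oxidative addition. Fluoride from Bu3SnF attacks the silicon of 13 and gives the tributyltin enolate of pentan-2-one with the enolate position unchanged; this transmetalates to the arylpalladium bromide, and reductive elimination from the carbon-bound palladium enolate forms the C6–CH2 bond and returns zerovalent palladium. The closest known reaction type is the palladium-catalysed arylation of methyl-ketone enol silanes with aryl bromides in the presence of a tin fluoride. No ring is closed and no stereocentre is formed. Site selectivity (terminal CH2 against C3 of the ketone) is required and is secured by the preformed less-substituted enol silane. Mono-arylation is required and is favoured by the bulky phosphine and by the congested product. Chemoselectivity against the aryl ester and the benzyl ester is required and rests on the absence of alkoxide or amide base, helped by the two ortho substituents that shield the ring A ester carbonyl from the enol oxygen of the product.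

Step 11
Reactants: 14 3-(benzyloxy)-4-(benzyloxycarbonyl)-5-propylphenyl 2-(benzyloxy)-4-methoxy-6-(2-oxopentyl)benzoate
Product: 15 2-hydroxy-4-{[2-hydroxy-4-methoxy-6-(2-oxopentyl)benzoyl]oxy}-6-propylbenzoic acid
Conditions: H2 (1 atm), 10% Pd/C, EtOAc, rt
Reagents that add atoms: none
Why: Hydrogenolysis of two aryl benzyl ethers and one benzyl ester under neutral conditions; the aliphatic ketone, the aryl ester and the aryl–CH2 bond are not reduced at ambient pressure, and no acid or base is present to trigger enol-lactonisation.

## Compound list

1 | 1-bromo-3,5-dimethoxybenzene | COc1cc(Br)cc(OC)c1 | starting material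
2 | 2-bromo-4,6-dimethoxybenzaldehyde | COc1cc(Br)c(C=O)c(OC)c1 | intermediate
3 | 2-bromo-6-hydroxy-4-methoxybenzaldehyde | COc1cc(O)c(C=O)c(Br)c1 | intermediate
4 | 2-(benzyloxy)-6-bromo-4-methoxybenzaldehyde | COc1cc(Br)c(C=O)c(OCc2ccccc2)c1 | intermediate
5 | 2-(benzyloxy)-6-bromo-4-methoxybenzoic acid | COc1cc(Br)c(C(=O)O)c(OCc2ccccc2)c1 | intermediate
6 | 5-propylbenzene-1,3-diol | CCCc1cc(O)cc(O)c1 | starting material
7 | 2,4-dihydroxy-6-propylbenzaldehyde | CCCc1cc(O)cc(O)c1C=O | intermediate
8 | 2-(benzyloxy)-6-bromo-4-methoxybenzoyl chloride | COc1cc(Br)c(C(Cl)=O)c(OCc2ccccc2)c1 | intermediate (not isolated)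
9 | 4-formyl-3-hydroxy-5-propylphenyl 2-(benzyloxy)-6-bromo-4-methoxybenzoate | COc1cc(Br)c(C(=O)Oc2cc(O)c(C=O)c(CCC)c2)c(OCc2ccccc2)c1 | intermediate
10 | 4-{[2-(benzyloxy)-6-bromo-4-methoxybenzoyl]oxy}-2-hydroxy-6-propylbenzoic acid | COc1cc(Br)c(C(=O)Oc2cc(O)c(C(=O)O)c(CCC)c2)c(OCc2ccccc2)c1 | intermediate
11 | 3-(benzyloxy)-4-(benzyloxycarbonyl)-5-propylphenyl 2-(benzyloxy)-6-bromo-4-methoxybenzoate | COc1cc(Br)c(C(=O)Oc2cc(CCC)c(C(=O)OCc3ccccc3)c(OCc3ccccc3)c2)c(OCc2ccccc2)c1 | intermediate
12 | pentan-2-one | CCCC(C)=O | starting material
13 | 2-(trimethylsilyloxy)pent-1-ene | CCCC(=C)O[Si](C)(C)C | intermediate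
14 | 3-(benzyloxy)-4-(benzyloxycarbonyl)-5-propylphenyl 2-(benzyloxy)-4-methoxy-6-(2-oxopentyl)benzoate | CCCC(=O)Cc1cc(OC)cc(OCc2ccccc2)c1C(=O)Oc1cc(CCC)c(C(=O)OCc2ccccc2)c(OCc2ccccc2)c1 | intermediate
15 | 2-hydroxy-4-{[2-hydroxy-4-methoxy-6-(2-oxopentyl)benzoyl]oxy}-6-propylbenzoic acid | CCCC(=O)Cc1cc(OC)cc(O)c1C(=O)Oc1cc(O)c(C(=O)O)c(CCC)c1 | target

## Step count and risks

Total step count: 11. Longest linear sequence: 9 steps (steps 1, 2, 3, 4, 6, 7, 8, 10, 11).

**Step 10 (key step).**
- What may go wrong: proton exchange between the tin enolate and the more acidic benzylic ketone of the product. The resulting product enolate can close onto the neighbouring aryl ester with expulsion of ring B, or be arylated a second time.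
- Also possible: migration of the enolate position by the same proton transfer, giving arylation at C3 of the ketone, and reduction of the C–Br bond if transmetalation to the ortho-ester-chelated arylpalladium species is slow.
- Fallback (no enolate in the presence of the aryl ester): bromide 11 would be coupled in a Suzuki–Miyaura allylation (PdCl2(dppf), CsF, THF, 65 °C) with 4,4,5,5-tetramethyl-2-(2-methylidenepentyl)-1,3,2-dioxaborolane F1, prepared beforehand by borylation of the corresponding allylic halide. This should give 3-(benzyloxy)-4-(benzyloxycarbonyl)-5-propylphenyl 2-(benzyloxy)-4-methoxy-6-(2-methylidenepentyl)benzoate F2. Lemieux–Johnson cleavage of its 1,1-disubstituted alkene (OsO4 cat., NaIO4, 2,6-lutidine, dioxane/H2O, rt) would unveil the ketone and rejoin the route at 14.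

**Step 11.**
- What may go wrong: enol-lactonisation of the freed keto ester with loss of ring B on the catalyst surface or during concentration, and slow cleavage of the hindered benzyl ether next to the ester, which prolongs exposure and invites reduction of the ketone.
- Fallback: non-reductive Lewis-acid debenzylation of 14 with BCl3 and pentamethylbenzene as benzyl-cation scavenger in CH2Cl2 at −78 °C, which should give 15 directly without a metal surface or hydrogen.

**Step 7.**
- What may go wrong: electrophilic chlorination of the phenolic ring B by hypochlorous acid in competition with the scavenger, and sluggish oxidation of the hydrogen-bonded aldehyde.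
- Fallback (change of order): 9 would first be benzylated at the chelated hydroxyl (BnBr, K2CO3, DMF) to 3-(benzyloxy)-4-formyl-5-propylphenyl 2-(benzyloxy)-6-bromo-4-methoxybenzoate F3. Pinnick oxidation without a free phenol would give 2-(benzyloxy)-4-{[2-(benzyloxy)-6-bromo-4-methoxybenzoyl]oxy}-6-propylbenzoic acid F4. Carboxylate alkylation (BnBr, KHCO3, DMF, rt) would rejoin the route at 11, bypassing 10.

**Step 8.**
- What may go wrong: intermolecular acyl transfer from the activated aryl ester to phenoxide or carbonate at the temperature needed to alkylate the chelated hydroxyl, and incomplete etherification of that hydroxyl.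
- Fallback (two mechanistically different alkylations): 10 would be esterified at the carboxylate only (BnBr, KHCO3, DMF, rt) to 4-(benzyloxycarbonyl)-3-hydroxy-5-propylphenyl 2-(benzyloxy)-6-bromo-4-methoxybenzoate F5. The remaining phenol would then be benzylated under neutral Mitsunobu conditions (BnOH, PPh3, DIAD, THF, 0 °C → rt), rejoining the route at 11.

## Further compounds

F1 | step 10 | 4,4,5,5-tetramethyl-2-(2-methylidenepentyl)-1,3,2-dioxaborolane | CCCC(=C)CB1OC(C)(C)C(C)(C)O1
F2 | step 10 | 3-(benzyloxy)-4-(benzyloxycarbonyl)-5-propylphenyl 2-(benzyloxy)-4-methoxy-6-(2-methylidenepentyl)benzoate | CCCC(=C)Cc1cc(OC)cc(OCc2ccccc2)c1C(=O)Oc1cc(CCC)c(C(=O)OCc2ccccc2)c(OCc2ccccc2)c1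
F0 | step 11 | none | none
F3 | step 7 | 3-(benzyloxy)-4-formyl-5-propylphenyl 2-(benzyloxy)-6-bromo-4-methoxybenzoate | COc1cc(Br)c(C(=O)Oc2cc(CCC)c(C=O)c(OCc3ccccc3)c2)c(OCc2ccccc2)c1
F4 | step 7 | 2-(benzyloxy)-4-{[2-(benzyloxy)-6-bromo-4-methoxybenzoyl]oxy}-6-propylbenzoic acid | COc1cc(Br)c(C(=O)Oc2cc(CCC)c(C(=O)O)c(OCc3ccccc3)c2)c(OCc2ccccc2)c1
F5 | step 8 | 4-(benzyloxycarbonyl)-3-hydroxy-5-propylphenyl 2-(benzyloxy)-6-bromo-4-methoxybenzoate | COc1cc(Br)c(C(=O)Oc2cc(O)c(C(=O)OCc3ccccc3)c(CCC)c2)c(OCc2ccccc2)c1
A1 | alternative 1 | 3-(benzyloxy)-4-(benzyloxycarbonyl)-5-propylphenyl 2-hydroxy-4-methoxy-6-[(2-propyl-1,3-dioxolan-2-yl)methyl]benzoate | CCCC1(Cc2cc(OC)cc(O)c2C(=O)Oc2cc(CCC)c(C(=O)OCc3ccccc3)c(OCc3ccccc3)c2)OCCO1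
A2 | alternative 1 | 3-(benzyloxy)-4-(benzyloxycarbonyl)-5-propylphenyl 4-(2-propyl-1,3-dioxolan-2-yl)but-2-ynoate | CCCC1(CC#CC(=O)Oc2cc(CCC)c(C(=O)OCc3ccccc3)c(OCc3ccccc3)c2)OCCO1
A3 | alternative 1 | 1,3-dimethoxy-1-(trimethylsilyloxy)buta-1,3-diene | COC(=C)C=C(OC)O[Si](C)(C)C
A4 | alternative 2 | 4-(benzyloxycarbonyl)-3-hydroxy-5-propylphenyl 2-(benzyloxy)-4-methoxy-6-[(2-propyl-1,3-dioxolan-2-yl)methyl]benzoate | CCCC1(Cc2cc(OC)cc(OCc3ccccc3)c2C(=O)Oc2cc(O)c(C(=O)OCc3ccccc3)c(CCC)c2)OCCO1
A5 | alternative 2 | 4-(benzyloxy)-4-(trimethylsilyloxy)buta-1,3-dien-2-yl 2-(benzyloxy)-4-methoxy-6-[(2-propyl-1,3-dioxolan-2-yl)methyl]benzoate | CCCC1(Cc2cc(OC)cc(OCc3ccccc3)c2C(=O)OC(=C)C=C(OCc2ccccc2)O[Si](C)(C)C)OCCO1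
A6 | alternative 2 | benzyl hex-2-ynoate | CCCC#CC(=O)OCc1ccccc1
A7 | alternative 3 | 3-(benzyloxy)-4-(benzyloxycarbonyl)-5-propylphenyl 2-(benzyloxy)-4-methoxy-6-[(2-propyl-1,3-dioxolan-2-yl)methyl]benzoate | CCCC1(Cc2cc(OC)cc(OCc3ccccc3)c2C(=O)Oc2cc(CCC)c(C(=O)OCc3ccccc3)c(OCc3ccccc3)c2)OCCO1
A8 | alternative 3 | 2-(benzyloxy)-4-methoxy-6-[(2-propyl-1,3-dioxolan-2-yl)methyl]benzoic acid | CCCC1(Cc2cc(OC)cc(OCc3ccccc3)c2C(=O)O)OCCO1
A9 | alternative 3 | [3-(benzyloxy)-4-(benzyloxycarbonyl)-5-propylphenyl]boronic acid | CCCc1cc(B(O)O)cc(OCc2ccccc2)c1C(=O)OCc1ccccc1
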